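## Retrosynthetic overview

1. The C7 3-phenylpropanoate (acylation) and the (Z)-ylidenebutenolide are removed last; the butenolide goes back to a C1' aldehyde plus 3-methyl-2-silyloxyfuran (vinylogous Mukaiyama aldol, dehydration), and the C7 oxygen to allylic oxidation of the ring-B alkene followed by a reagent-controlled ketone reduction.
2. C1 and C1' come together from an Ireland–Claisen rearrangement of the C3 propionate of a C1=C2 cyclopentenol (C3–O to C1–C chirality transfer, trans to the C4 methyl); that alcohol comes from a C1 ketone by enone formation, epoxidation and Wharton transposition, and is resolved enzymatically.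
3. The spiro ketone is made in one operation from an acyclic silyl dienone and isoprene: Nazarov closure of ring A through the C3–C4 bond, then Diels–Alder closure of ring B on the C5 methylene that the cyclisation releases.
4. Enabling feature: C1 of ring A (cyclopentane C1–C5) can be a carbonyl, which makes C3 (CH2) and C4 (CH–CH3) the two termini of a cross-conjugated dienone C3=C2–C1(=O)–C5=C4; the spiro atom C5 is its α-carbon and carries CH2SiMe3 (the future C6 of ring B, cyclohexene C5–C10), which ends the cyclisation as an exocyclic alkene.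
5. Ring order: ring A (cyclopentanone) first, ring B (spiro cyclohexene) second in the same operation, butenolide ring last.

Key step: step 4

Remark: atom numbers are those of the target's spiro[4.5]decane skeleton throughout (C1 carries the side chain, C2 and C3 are the ring-A methylenes, C4 carries the methyl, C5 is the spiro atom, C6 is the ring-B methylene next to C7, C7 carries the ester oxygen, C8=C9 is the alkene, C10 is the allylic methylene, C1' is the side-chain CH(CH3)). Compounds 9 to 14 are racemic; their SMILES show the enantiomer that step 8 carries forward.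

## Route

Step 1
Reactants: 1 diethyl {2-[methoxy(methyl)amino]-2-oxoethyl}phosphonate; 2 (iodomethyl)trimethylsilane
Product: 3 diethyl {1-[methoxy(methyl)amino]-1-oxo-3-(trimethylsilyl)propan-2-yl}phosphonate (racemic)
Conditions: NaH (1.1 equiv), DME, 0 °C; then 2, 70 °C
Reagents that add atoms: none
Why: C-alkylation (SN2) of the sodium salt of the phosphonoacetamide by the α-silyl iodide, the reaction type used for the corresponding silylmethyl phosphonoacetate ester; the new stereocentre is racemic and disappears in step 2.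

Step 2
Reactants: 3 diethyl {1-[methoxy(methyl)amino]-1-oxo-3-(trimethylsilyl)propan-2-yl}phosphonate; 4 acetaldehyde
Product: 5 N-methoxy-N-methyl-2-[(trimethylsilyl)methyl]but-2-enamide (mixture of alkene isomers)
Conditions: NaH (1.05 equiv), THF, 0 °C; then 4 (3 equiv), 0 to 25 °C
Reagents that add atoms: none
Why: Horner–Wadsworth–Emmons olefination installs the propenyl arm that becomes C4 and its methyl; the alkene geometry need not be controlled because both isomers converge in step 4.

Step 3
Reactants: 5 N-methoxy-N-methyl-2-[(trimethylsilyl)methyl]but-2-enamide; 6 vinylmagnesium bromide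
Product: 7 4-[(trimethylsilyl)methyl]hexa-1,4-dien-3-one (mixture of alkene isomers)
Conditions: CH2=CHMgBr (1.3 equiv), THF, −20 to 0 °C; inverse quench into cold 1 M HCl
Reagents that add atoms: none
Why: Weinreb ketone synthesis, in which the chelated tetrahedral adduct prevents a second addition and the acidic inverse quench keeps the released amine from adding to the new vinyl ketone.

Step 4
Reactants: 7 4-[(trimethylsilyl)methyl]hexa-1,4-dien-3-one; 8 isoprene
Product: 10 rac-(4S,5R)-4,8-dimethylspiro[4.5]dec-8-en-1-one, via methylene ketone 9 (not isolated)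
Conditions: FeCl3 (1.05 equiv), CH2Cl2, −30 °C; cold aq. NaHCO3 wash, Na2SO4, no concentration; then 8 (5 equiv), Me2AlCl (0.2 equiv), CH2Cl2, −78 to −20 °C
Reagents that add atoms: none
Why: FeCl3 activates the cross-conjugated dienone 7 as a 3-oxidopentadienyl cation that undergoes conrotatory 4π-electrocyclisation (Nazarov cyclisation), joining the vinyl terminus C3 to the propenyl terminus C4 and thereby closing ring A through the C3–C4 bond. The oxyallyl cation so formed is β to silicon at C5 and collapses by loss of the silyl group to the exocyclic C5=C6 alkene rather than by loss of H-4, which preserves the new C4 stereocentre and unmasks the s-cis methylene ketone 9; the closest precedent is the FeCl3-promoted Nazarov cyclisation of α-(trimethylsilylmethyl) divinyl ketones to α-methylenecyclopentanones. Ring B is then closed by a Me2AlCl-catalysed Diels–Alder reaction ([4+2] cycloaddition) of 9 with isoprene, which forms C5–C10 and C6–C7 and makes C5 the spiro quaternary centre. C4 arises racemic (both alkene isomers of 7 converge, the geometry only reversing the sense of conrotation), and C5 is controlled by C4 because the diene adds to the methylene face anti to the C4 methyl, which leaves C6 syn to that methyl. The step needs para regioselectivity (isoprene methyl 1,4 to C5), which Lewis-acid coordination of the s-cis enone secures, and exocyclic termination, which the β-silicon effect secures. Low temperature and immediate use of 9 are required to suppress migration of its double bond into the ring and its dimerisation.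

Step 5
Reactants: 10 rac-(4S,5R)-4,8-dimethylspiro[4.5]dec-8-en-1-one
Product: 12 rac-(4S,5R)-4,8-dimethylspiro[4.5]deca-2,8-dien-1-one, via silyl enol ether 11 (not isolated)
Conditions: LiN(iPr)2, Me3SiCl, THF, −78 °C; then Pd(OAc)2 (10 mol%), O2 (1 atm), DMSO, 25 °C
Reagents that add atoms: none
Why: Saegusa–Ito oxidation (kinetic silyl enol ether, then palladium-mediated dehydrosilylation); only C2 can be enolised because C5 is quaternary, so the C2=C3 enone forms without regiochemical ambiguity.

Step 6
Reactants: 12 rac-(4S,5R)-4,8-dimethylspiro[4.5]deca-2,8-dien-1-one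
Product: 13 rac-2,3-epoxy-4,8-dimethylspiro[4.5]dec-8-en-1-one (oxirane on the ring-A face opposite to the 4-methyl)
Conditions: 30% aq. H2O2, NaOH (0.3 equiv), MeOH, 0 °C
Reagents that add atoms: hydrogen peroxide, OO
Why: Weitz–Scheffer nucleophilic epoxidation, in which hydroperoxide adds to C3 from the face anti to the adjacent C4 methyl and closes on the same face (sets C2 and C3), while the isolated electron-rich C8=C9 alkene does not react with the nucleophilic oxidant.

Step 7
Reactants: 13 rac-2,3-epoxy-4,8-dimethylspiro[4.5]dec-8-en-1-one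
Product: 14 rac-(3R,4R,5S)-4,8-dimethylspiro[4.5]deca-1,8-dien-3-ol (3-OH trans to the 4-methyl)
Conditions: N2H4·H2O, AcOH (cat.), MeOH, 0 to 25 °C
Reagents that add atoms: none
Why: Wharton transposition (hydrazone formation, oxirane opening, loss of N2) moves the alkene to C1=C2 and leaves the C3–O bond intact, so the C3 carbinol keeps the configuration set in step 6.

Step 8
Reactants: 14 rac-(3R,4R,5S)-4,8-dimethylspiro[4.5]deca-1,8-dien-3-ol; 15 vinyl propionate
Product: 16 (3R,4R,5S)-4,8-dimethylspiro[4.5]deca-1,8-dien-3-yl propanoate (single enantiomer)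
Conditions: 15 (3 equiv), immobilised Burkholderia cepacia lipase, tBuOMe, 30 °C, stopped near half conversion; the unreacted (3S)-alcohol is removed by chromatography
Reagents that add atoms: none
Why: Lipase-catalysed kinetic resolution by enantioselective transesterification; by the empirical large/medium-substituent model for secondary alcohols (large = branched C4 side, medium = vinylic C2) the enzyme should acylate the (3R)-alcohol, which is the enantiomer needed, so resolution and installation of the propionate for step 9 coincide.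

Step 9
Reactants: 16 (3R,4R,5S)-4,8-dimethylspiro[4.5]deca-1,8-dien-3-yl propanoate
Product: 19 (2S)-2-[(1R,4S,5R)-4,8-dimethylspiro[4.5]deca-2,8-dien-1-yl]propanoic acid, via silyl ketene acetal 17 (not isolated), via silyl ester 18 (not isolated)
Conditions: LiN(iPr)2, THF–DMPU (4:1), −78 °C; Me3SiCl–Et3N, −78 to 60 °C; then 1 M HCl
Reagents that add atoms: none
Why: Ireland–Claisen rearrangement of the (Z)-silyl ketene acetal: the [3,3] shift is suprafacial, so the C1–C1' bond forms on the ring face that carried the C3 oxygen, trans to the C4 methyl (sets C1), and a boat transition state with the enolate methyl outside, expected because a chair would force the ketene acetal under ring A against C10 and H-4, sets C1' as (S).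

Step 10
Reactants: 19 (2S)-2-[(1R,4S,5R)-4,8-dimethylspiro[4.5]deca-2,8-dien-1-yl]propanoic acid
Product: 20 (2S)-2-[(1R,4S,5R)-4,8-dimethylspiro[4.5]dec-8-en-1-yl]propanoic acid
Conditions: H2 (1 atm), RhCl(PPh3)3 (5 mol%), benzene–EtOH (1:1), 25 °C
Reagents that add atoms: none
Why: Homogeneous hydrogenation with RhCl(PPh3)3, which reduces the cis-disubstituted C2=C3 alkene much faster than the trisubstituted C8=C9 alkene; no stereocentre is formed.

Step 11
Reactants: 20 (2S)-2-[(1R,4S,5R)-4,8-dimethylspiro[4.5]dec-8-en-1-yl]propanoic acid; 21 N,O-dimethylhydroxylamine hydrochloride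
Product: 22 (2S)-N-methoxy-N-methyl-2-[(1R,4S,5R)-4,8-dimethylspiro[4.5]dec-8-en-1-yl]propanamide
Conditions: 21, EDC·HCl, 1-hydroxybenzotriazole (0.2 equiv), N-methylmorpholine, CH2Cl2, 0 to 25 °C
Reagents that add atoms: none
Why: Carbodiimide amide coupling to the Weinreb amide, which holds the carboxyl carbon as a latent aldehyde through the oxidation steps; the benzotriazole active ester limits epimerisation at C1'.

Step 12
Reactants: 22 (2S)-N-methoxy-N-methyl-2-[(1R,4S,5R)-4,8-dimethylspiro[4.5]dec-8-en-1-yl]propanamide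
Product: 23 (2S)-2-[(1R,4S,5S)-7-hydroxy-4,8-dimethylspiro[4.5]dec-8-en-1-yl]-N-methoxy-N-methylpropanamide (mixture of C7 epimers)
Conditions: SeO2 (0.5 equiv), tBuOOH (3 equiv), CH2Cl2, 25 °C
Reagents that add atoms: selenium dioxide, O=[Se]=O (oxygen donor, re-oxidised by tert-butyl hydroperoxide, CC(C)(C)OO)
Why: Riley allylic oxidation (ene reaction, then [2,3]-sigmatropic shift), which in 1-methylcyclohexenes functionalises the ring CH2 next to the methyl-bearing alkene carbon, here C7, while the neopentylic C10 is disfavoured; the C7 configuration is not controlled because step 13 erases it.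

Step 13
Reactants: 23 (2S)-2-[(1R,4S,5S)-7-hydroxy-4,8-dimethylspiro[4.5]dec-8-en-1-yl]-N-methoxy-N-methylpropanamide
Product: 24 (2S)-2-[(1R,4S,5S)-4,8-dimethyl-7-oxospiro[4.5]dec-8-en-1-yl]-N-methoxy-N-methylpropanamide
Conditions: Dess–Martin periodinane, CH2Cl2, 0 to 25 °C
Reagents that add atoms: none
Why: Dess–Martin oxidation of the allylic alcohols converges both C7 epimers (and any enone already formed in step 12) on one 2-methylcyclohexenone.

Step 14
Reactants: 24 (2S)-2-[(1R,4S,5S)-4,8-dimethyl-7-oxospiro[4.5]dec-8-en-1-yl]-N-methoxy-N-methylpropanamide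
Product: 25 (2S)-2-[(1R,4S,5S,7S)-7-hydroxy-4,8-dimethylspiro[4.5]dec-8-en-1-yl]-N-methoxy-N-methylpropanamide
Conditions: (R)-2-methyl-CBS-oxazaborolidine [(R)-1-methyl-3,3-diphenyltetrahydro-1H,3H-pyrrolo[1,2-c][1,3,2]oxazaborole] (0.2 equiv), catecholborane, toluene, −78 °C
Reagents that add atoms: none
Why: Corey–Bakshi–Shibata reduction under reagent control: with the (R)-catalyst and the α-methylalkenyl arm as the large group, hydride should be delivered to the carbonyl face that gives the (7S)-allylic alcohol, and catecholborane at −78 °C spares the Weinreb amide.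

Step 15
Reactants: 25 (2S)-2-[(1R,4S,5S,7S)-7-hydroxy-4,8-dimethylspiro[4.5]dec-8-en-1-yl]-N-methoxy-N-methylpropanamide; 26 3-phenylpropanoyl chloride
Product: 27 (1R,4S,5S,7S)-1-{(2S)-1-[methoxy(methyl)amino]-1-oxopropan-2-yl}-4,8-dimethylspiro[4.5]dec-8-en-7-yl 3-phenylpropanoate
Conditions: 26, pyridine, 4-(dimethylamino)pyridine (0.1 equiv), CH2Cl2, 0 to 25 °C
Reagents that add atoms: none
Why: Nucleophile-catalysed acyl transfer to the secondary allylic alcohol, with retention at C7 because the C7–O bond is not broken.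

Step 16
Reactants: 27 (1R,4S,5S,7S)-1-{(2S)-1-[methoxy(methyl)amino]-1-oxopropan-2-yl}-4,8-dimethylspiro[4.5]dec-8-en-7-yl 3-phenylpropanoate
Product: 28 (1R,4S,5S,7S)-4,8-dimethyl-1-[(2S)-1-oxopropan-2-yl]spiro[4.5]dec-8-en-7-yl 3-phenylpropanoate
Conditions: Cp2Zr(H)Cl (1.6 equiv), THF, 25 °C; then wet silica gel
Reagents that add atoms: none
Why: Chemoselective amide-to-aldehyde reduction by hydrozirconation of the amide carbonyl with Cp2Zr(H)Cl, which stops at a stable zirconium aminal and is known to leave esters, the trisubstituted alkene and the α-stereocentre untouched.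

Step 17
Reactants: 29 3-methylfuran-2(5H)-one
Product: 30 3-methyl-2-(trimethylsilyloxy)furan
Conditions: Me3SiOTf, Et3N, CH2Cl2, 0 °C
Reagents that add atoms: trimethylsilyl trifluoromethanesulfonate, C[Si](C)(C)OS(=O)(=O)C(F)(F)F
Why: O-silylation of the butenolide dienolate (soft enolisation) gives the aromatic silyloxyfuran nucleophile.

Step 18
Reactants: 28 (1R,4S,5S,7S)-4,8-dimethyl-1-[(2S)-1-oxopropan-2-yl]spiro[4.5]dec-8-en-7-yl 3-phenylpropanoate; 30 3-methyl-2-(trimethylsilyloxy)furan
Product: 32 (1R,4S,5S,7S)-1-[(2S)-1-hydroxy-1-(4-methyl-5-oxo-2,5-dihydrofuran-2-yl)propan-2-yl]-4,8-dimethylspiro[4.5]dec-8-en-7-yl 3-phenylpropanoate (mixture at the two new centres), via silyl ether 31 (not isolated)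
Conditions: 30 (1.5 equiv), Me3SiOTf (0.1 equiv), CH2Cl2, −78 °C; then 1 M HCl, THF, 0 °C
Reagents that add atoms: none
Why: Vinylogous Mukaiyama aldol addition through C5 of the silyloxyfuran; the two new stereocentres form as a mixture that does not matter because both become sp2 in step 19, and −78 °C avoids epimerisation at C1'.

Step 19
Reactants: 32 (1R,4S,5S,7S)-1-[(2S)-1-hydroxy-1-(4-methyl-5-oxo-2,5-dihydrofuran-2-yl)propan-2-yl]-4,8-dimethylspiro[4.5]dec-8-en-7-yl 3-phenylpropanoate
Product: 34 (1R,4S,5S,7S)-4,8-dimethyl-1-{(2S)-1-[(2Z)-4-methyl-5-oxofuran-2(5H)-ylidene]propan-2-yl}spiro[4.5]dec-8-en-7-yl 3-phenylpropanoate (CNP0260277.1), via mesylate 33 (not isolated)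
Conditions: MeSO2Cl, Et3N, CH2Cl2, 0 °C; then DBU, 0 to 25 °C
Reagents that add atoms: none
Why: Mesylation, then E1cB elimination through the butenolide dienolate, gives the γ-alkylidenebutenolide; the (Z)-isomer is expected as the thermodynamically preferred geometry (alkyl group syn to the ring oxygen, away from H-3 of the lactone).

## Compound list

1 | diethyl {2-[methoxy(methyl)amino]-2-oxoethyl}phosphonate | CCOP(=O)(CC(=O)N(C)OC)OCC | starting material
2 | (iodomethyl)trimethylsilane | C[Si](C)(C)CI | starting material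
3 | diethyl {1-[methoxy(methyl)amino]-1-oxo-3-(trimethylsilyl)propan-2-yl}phosphonate (racemic) | CCOP(=O)(OCC)C(C[Si](C)(C)C)C(=O)N(C)OC | intermediate
4 | acetaldehyde | CC=O | starting material
5 | N-methoxy-N-methyl-2-[(trimethylsilyl)methyl]but-2-enamide (alkene isomer mixture; isomer with CH3 cis to CH2SiMe3 shown) | C/C=C(\C[Si](C)(C)C)C(=O)N(C)OC | intermediate
6 | vinylmagnesium bromide | C=C[Mg]Br | starting material
7 | 4-[(trimethylsilyl)methyl]hexa-1,4-dien-3-one (alkene isomer mixture; same isomer shown) | C/C=C(\C[Si](C)(C)C)C(=O)C=C | intermediate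
8 | isoprene (2-methylbuta-1,3-diene) | CC(=C)C=C | starting material
9 | rac-3-methyl-2-methylidenecyclopentan-1-one ((3S) shown) | O=C1CC[C@H](C)C1=C | intermediate
10 | rac-(4S,5R)-4,8-dimethylspiro[4.5]dec-8-en-1-one (4-methyl syn to C6) | O=C1CC[C@H](C)[C@@]12CC=C(C)CC2 | intermediate
11 | rac-trimethyl{[4,8-dimethylspiro[4.5]deca-1,8-dien-1-yl]oxy}silane (configuration as 10) | C[Si](C)(C)OC1=CC[C@H](C)[C@@]12CC=C(C)CC2 | intermediate
12 | rac-(4S,5R)-4,8-dimethylspiro[4.5]deca-2,8-dien-1-one | O=C1C=C[C@H](C)[C@@]12CC=C(C)CC2 | intermediate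
13 | rac-2,3-epoxy-4,8-dimethylspiro[4.5]dec-8-en-1-one (oxirane anti to the 4-methyl; 4-methyl syn to C6) | O=C1[C@H]2O[C@H]2[C@H](C)[C@@]13CC=C(C)CC3 | intermediate
14 | rac-(3R,4R,5S)-4,8-dimethylspiro[4.5]deca-1,8-dien-3-ol (3-OH trans to the 4-methyl) | C1=C[C@@H](O)[C@H](C)[C@@]12CC=C(C)CC2 | intermediate
15 | vinyl propionate | CCC(=O)OC=C | starting material
16 | (3R,4R,5S)-4,8-dimethylspiro[4.5]deca-1,8-dien-3-yl propanoate | C1=C[C@@H](OC(=O)CC)[C@H](C)[C@@]12CC=C(C)CC2 | intermediate
17 | (3R,4R,5S)-4,8-dimethyl-3-{[(1Z)-1-(trimethylsilyloxy)prop-1-en-1-yl]oxy}spiro[4.5]deca-1,8-diene | C1=C[C@@H](O/C(O[Si](C)(C)C)=C/C)[C@H](C)[C@@]12CC=C(C)CC2 | intermediate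
18 | trimethylsilyl (2S)-2-[(1R,4S,5R)-4,8-dimethylspiro[4.5]deca-2,8-dien-1-yl]propanoate | C[Si](C)(C)OC(=O)[C@@H](C)[C@H]1C=C[C@H](C)[C@@]12CC=C(C)CC2 | intermediate
19 | (2S)-2-[(1R,4S,5R)-4,8-dimethylspiro[4.5]deca-2,8-dien-1-yl]propanoic acid | OC(=O)[C@@H](C)[C@H]1C=C[C@H](C)[C@@]12CC=C(C)CC2 | intermediate
20 | (2S)-2-[(1R,4S,5R)-4,8-dimethylspiro[4.5]dec-8-en-1-yl]propanoic acid | OC(=O)[C@@H](C)[C@H]1CC[C@H](C)[C@@]12CC=C(C)CC2 | intermediate
21 | N,O-dimethylhydroxylamine hydrochloride | CNOC.Cl | starting material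
22 | (2S)-N-methoxy-N-methyl-2-[(1R,4S,5R)-4,8-dimethylspiro[4.5]dec-8-en-1-yl]propanamide | CON(C)C(=O)[C@@H](C)[C@H]1CC[C@H](C)[C@@]12CC=C(C)CC2 | intermediate
23 | (2S)-2-[(1R,4S,5S)-7-hydroxy-4,8-dimethylspiro[4.5]dec-8-en-1-yl]-N-methoxy-N-methylpropanamide (C7 epimer mixture) | CON(C)C(=O)[C@@H](C)[C@H]1CC[C@H](C)[C@@]12CC=C(C)C(O)C2 | intermediate
24 | (2S)-2-[(1R,4S,5S)-4,8-dimethyl-7-oxospiro[4.5]dec-8-en-1-yl]-N-methoxy-N-methylpropanamide | CON(C)C(=O)[C@@H](C)[C@H]1CC[C@H](C)[C@@]12CC=C(C)C(=O)C2 | intermediate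
25 | (2S)-2-[(1R,4S,5S,7S)-7-hydroxy-4,8-dimethylspiro[4.5]dec-8-en-1-yl]-N-methoxy-N-methylpropanamide | CON(C)C(=O)[C@@H](C)[C@H]1CC[C@H](C)[C@@]12CC=C(C)[C@@H](O)C2 | intermediate
26 | 3-phenylpropanoyl chloride | O=C(Cl)CCc1ccccc1 | starting material
27 | (1R,4S,5S,7S)-1-{(2S)-1-[methoxy(methyl)amino]-1-oxopropan-2-yl}-4,8-dimethylspiro[4.5]dec-8-en-7-yl 3-phenylpropanoate | CON(C)C(=O)[C@@H](C)[C@H]1CC[C@H](C)[C@@]12CC=C(C)[C@@H](OC(=O)CCc3ccccc3)C2 | intermediate
28 | (1R,4S,5S,7S)-4,8-dimethyl-1-[(2S)-1-oxopropan-2-yl]spiro[4.5]dec-8-en-7-yl 3-phenylpropanoate | O=C[C@@H](C)[C@H]1CC[C@H](C)[C@@]12CC=C(C)[C@@H](OC(=O)CCc3ccccc3)C2 | intermediate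
29 | 3-methylfuran-2(5H)-one | CC1=CCOC1=O | starting material
30 | 3-methyl-2-(trimethylsilyloxy)furan | Cc1ccoc1O[Si](C)(C)C | intermediate
31 | O-trimethylsilyl ether of 32 (mixture at the two new centres) | CC1=CC(OC1=O)C(O[Si](C)(C)C)[C@@H](C)[C@H]2CC[C@H](C)[C@@]23CC=C(C)[C@@H](OC(=O)CCc4ccccc4)C3 | intermediate
32 | (1R,4S,5S,7S)-1-[(2S)-1-hydroxy-1-(4-methyl-5-oxo-2,5-dihydrofuran-2-yl)propan-2-yl]-4,8-dimethylspiro[4.5]dec-8-en-7-yl 3-phenylpropanoate (mixture at the two new centres) | CC1=CC(OC1=O)C(O)[C@@H](C)[C@H]2CC[C@H](C)[C@@]23CC=C(C)[C@@H](OC(=O)CCc4ccccc4)C3 | intermediate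
33 | methanesulfonate of 32 (mixture at the two new centres) | CC1=CC(OC1=O)C(OS(C)(=O)=O)[C@@H](C)[C@H]2CC[C@H](C)[C@@]23CC=C(C)[C@@H](OC(=O)CCc4ccccc4)C3 | intermediate
34 | (1R,4S,5S,7S)-4,8-dimethyl-1-{(2S)-1-[(2Z)-4-methyl-5-oxofuran-2(5H)-ylidene]propan-2-yl}spiro[4.5]dec-8-en-7-yl 3-phenylpropanoate (CNP0260277.1) | CC1=C/C(=C/[C@@H](C)[C@H]2CC[C@H](C)[C@@]23CC=C(C)[C@@H](OC(=O)CCc2ccccc2)C3)OC1=O | target

## Step count and risks

Total step count: 19. Longest linear sequence: 18 steps (steps 1 to 16, 18 and 19); step 17 is a one-step side branch.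

The three steps most likely to fail are steps 4, 7 and 9.

Step 4 (key step). What may go wrong: during the hand-over between the two Lewis acids the free methylene ketone can be lost through acid-mediated migration of the exocyclic double bond into the ring and through self-condensation. The fallback sets out from 7 and returns to the route at 10. The FeCl3 Nazarov mixture is quenched at −30 °C directly into thiophenol/Et3N, so that the methylene ketone is captured by conjugate addition as the storable 3-methyl-2-[(phenylsulfanyl)methyl]cyclopentan-1-one F1. NaIO4 in aqueous methanol then gives the sulfoxide 3-methyl-2-[(phenylsulfinyl)methyl]cyclopentan-1-one F2. Heating F2 with excess isoprene in toluene at 110 °C (sealed tube) releases the methylene ketone slowly by thermal sulfoxide syn-elimination, so that it is consumed at low stationary concentration in a thermal Diels–Alder reaction to give 10.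

Step 7. What may go wrong: slow hydrazone formation at the carbonyl flanked by the quaternary C5, and diversion of the vinyl diazene intermediate into reduction or solvolysis pathways. The fallback sets out from 13 and returns at 14. NaBH4 (MeOH, 0 °C) reduces the ketone to the epoxy alcohol 2,3-epoxy-4,8-dimethylspiro[4.5]dec-8-en-1-ol F3 (either C1 epimer serves). 1,1'-Thiocarbonyldiimidazole converts it into O-(2,3-epoxy-4,8-dimethylspiro[4.5]dec-8-en-1-yl) 1H-imidazole-1-carbothioate F4. Bu3SnH with azobisisobutyronitrile in benzene at 80 °C then generates the C1 radical (Barton–McCombie-type C–O cleavage), the adjacent oxirane opens to the C3 alkoxy radical, and hydrogen transfer gives 14 with the C3–O bond untouched.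

Step 9. What may go wrong: erosion of the C1' configuration through leakage between boat and chair transition states or through incomplete control of enolate geometry, and slow bond formation next to the quaternary C5. The fallback sets out from 14 and returns at 20.
- The resolution of step 8 is run with vinyl acetate to give (3R,4R,5S)-4,8-dimethylspiro[4.5]deca-1,8-dien-3-yl acetate F5.
- Its Ireland–Claisen rearrangement (LiN(iPr)2, Me3SiCl, THF, −78 to 60 °C, acidic work-up) creates only C1, by the same suprafacial transfer, and gives 2-[4,8-dimethylspiro[4.5]deca-2,8-dien-1-yl]acetic acid F6 (side chain trans to the 4-methyl).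
- Hydrogenation as in step 10 gives 2-[4,8-dimethylspiro[4.5]dec-8-en-1-yl]acetic acid F7.
- Activation as the pivaloyl mixed anhydride and reaction with lithiated (S)-4-benzyl-1,3-oxazolidin-2-one gives the N-acyl oxazolidinone F8.
- Evans methylation (NaN(SiMe3)2, MeI, THF, −78 °C) sets C1' as (S) under auxiliary control and gives the methylated N-acyl oxazolidinone F9.
- LiOH/H2O2 removes the auxiliary to give 20.

Further compounds

F1 | step 4 | 3-methyl-2-[(phenylsulfanyl)methyl]cyclopentan-1-one (racemic, both C2 epimers) | O=C1CC[C@H](C)C1CSc2ccccc2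
F2 | step 4 | 3-methyl-2-[(phenylsulfinyl)methyl]cyclopentan-1-one (racemic, isomer mixture at C2 and sulfur) | O=C1CC[C@H](C)C1CS(=O)c2ccccc2
F3 | step 7 | 2,3-epoxy-4,8-dimethylspiro[4.5]dec-8-en-1-ol (racemic, oxirane anti to the 4-methyl, C1 epimers) | OC1[C@H]2O[C@H]2[C@H](C)[C@@]13CC=C(C)CC3
F4 | step 7 | O-(2,3-epoxy-4,8-dimethylspiro[4.5]dec-8-en-1-yl) 1H-imidazole-1-carbothioate (racemic, C1 epimers) | S=C(n1ccnc1)OC2[C@H]3O[C@H]3[C@H](C)[C@@]24CC=C(C)CC4
F5 | step 9 | (3R,4R,5S)-4,8-dimethylspiro[4.5]deca-1,8-dien-3-yl acetate | C1=C[C@@H](OC(C)=O)[C@H](C)[C@@]12CC=C(C)CC2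
F6 | step 9 | 2-[4,8-dimethylspiro[4.5]deca-2,8-dien-1-yl]acetic acid (side chain trans to the 4-methyl, 4-methyl syn to C6) | OC(=O)C[C@H]1C=C[C@H](C)[C@@]12CC=C(C)CC2
F7 | step 9 | 2-[4,8-dimethylspiro[4.5]dec-8-en-1-yl]acetic acid (same configuration as F6) | OC(=O)C[C@H]1CC[C@H](C)[C@@]12CC=C(C)CC2
F8 | step 9 | (4S)-4-benzyl-3-{2-[4,8-dimethylspiro[4.5]dec-8-en-1-yl]acetyl}-1,3-oxazolidin-2-one (ring configuration as F7) | O=C(C[C@H]1CC[C@H](C)[C@@]12CC=C(C)CC2)N3[C@@H](Cc4ccccc4)COC3=O
F9 | step 9 | (4S)-4-benzyl-3-{(2S)-2-[(1R,4S,5R)-4,8-dimethylspiro[4.5]dec-8-en-1-yl]propanoyl}-1,3-oxazolidin-2-one | O=C([C@@H](C)[C@H]1CC[C@H](C)[C@@]12CC=C(C)CC2)N3[C@@H](Cc4ccccc4)COC3=O
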